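**Assumption:** the (S,S)-DACH-phenyl Trost ligand gives the (R)-aryl ether 6 from racemic epoxide 5 (the (R,R)-ligand is used if the opposite sense is observed). The SMILES puts the acid alkene as Z (CO2H cis to the chain CH2) and the other trisubstituted alkene as E.

## Retrosynthetic overview
- The molecule is cut at the sp3–sp2 bond C14–C15 (numbered along the chain from the ring: C16, C15, C14=C12 …). This gives a 2-vinylchromene, converted to its alkyl-9-BBN by hydroboration, and an (E)-vinyl iodide that already carries the (Z)-α-alkyl acrylate. The two halves have about 13 and 14 carbons.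
- The (Z)-acrylate comes from a Z-selective HWE of an (E)-iodo-aldehyde with a homoprenyl phosphonate. The iodo-aldehyde comes from carboalumination of 4-pentyn-1-ol.
- The chromene quaternary (S)-centre is set first, by Pd-catalysed asymmetric allylic etherification of isoprene monoepoxide with a bromophenol. The pyran ring is then closed by intramolecular Heck (C4a–C4 bond).
- The CH2OH left by the epoxide becomes C16 via aldehyde and methylenation. The aryl ring is built from o-cresol: para-oxygenation, mono-silylation, then ortho-bromination.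

## Route

**Step 1**
Reactants: 1 (o-cresol)
Product: 2 (2-methylbenzene-1,4-diol)
Conditions: K2S2O8, aq. NaOH, 0→20 °C, 24 h; then HCl, 60 °C
Reagents that add atoms: potassium persulfate, [K+].[K+].[O-]S(=O)(=O)OOS(=O)(=O)[O-]
Why: Elbs persulfate oxidation puts oxygen para to the phenoxide, and the ortho-methyl blocks only one ortho site. The aryl sulfate is hydrolysed to the hydroquinone.

**Step 2**
Reactants: 2
Product: 3 (4-(TBSO)-2-methylphenol)
Conditions: TBSCl (1.0 equiv), imidazole, CH2Cl2/DMF, 0 °C
Reagents that add atoms: TBSCl, C[Si](C)(C(C)(C)C)Cl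
Why: The OH next to the methyl is hindered, so silylation occurs at the free 4-OH. The minor regioisomer is removed by chromatography.

**Step 3**
Reactants: 3
Product: 4 (2-bromo-4-(TBSO)-6-methylphenol)
Conditions: NBS (1.0 equiv), i-Pr2NH (10 mol%), CH2Cl2, −78→20 °C
Reagents that add atoms: NBS, O=C1CCC(=O)N1Br
Why: Amine-catalysed NBS bromination is ortho-selective for phenols. The only free position ortho to the OH is C6, so electrophilic substitution there gives the bromide needed for the later Heck ring closure.

**Step 4**
Reactants: 4; 5 (racemic 2-methyl-2-vinyloxirane, isoprene monoepoxide)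
Product: 6 ((2R)-2-[2-bromo-4-(TBSO)-6-methylphenoxy]-2-methylbut-3-en-1-ol)
Conditions: Pd2(dba)3·CHCl3 (2.5 mol%), (S,S)-DACH-phenyl Trost ligand (7.5 mol%), CH2Cl2, 20 °C
Reagents that add atoms: none
Why: Pd-catalysed dynamic kinetic asymmetric allylic etherification. The racemic epoxide ionises to a π-allyl–Pd alkoxide whose two enantiomeric forms interconvert. The chiral ligand directs phenoxide attack at the more substituted terminus, forming the tertiary aryl ether and setting the quaternary centre.

**Step 5**
Reactants: 6
Product: 7 (((2R)-6-(TBSO)-2,8-dimethyl-2H-chromen-2-yl)methanol)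
Conditions: Pd(OAc)2 (10 mol%), PPh3 (20 mol%), Ag2CO3, MeCN, 80 °C
Reagents that add atoms: none
Why: Intramolecular Heck reaction. 6-endo aryl–Pd addition to the terminal vinyl carbon is followed by β-H elimination, giving the C3=C4 bond of the 2H-chromene. The stereocentre is untouched.

**Step 6**
Reactants: 7
Product: 8 ((2R)-6-(TBSO)-2,8-dimethyl-2H-chromene-2-carbaldehyde)
Conditions: Dess–Martin periodinane, NaHCO3, CH2Cl2, 0→20 °C
Reagents that add atoms: none
Why: Mild oxidation of the primary alcohol. The aldehyde has no α-H, so the quaternary centre cannot epimerise.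

**Step 7**
Reactants: 8
Product: 9 ((2S)-6-(TBSO)-2,8-dimethyl-2-vinyl-2H-chromene)
Conditions: Ph3PCH3Br, KHMDS, THF, 0→20 °C
Reagents that add atoms: methyltriphenylphosphonium bromide, C[P+](c1ccccc1)(c1ccccc1)c1ccccc1.[Br-] (supplies the =CH2 carbon)
Why: Wittig methylenation of the hindered aldehyde gives the terminal alkene for hydroboration. The descriptor changes from R to S only because of CIP priorities; the geometry is unchanged.

**Step 8**
Reactants: 10 (4-pentyn-1-ol)
Product: 11 ((E)-5-iodo-4-methylpent-4-en-1-ol)
Conditions: Me3Al, Cp2ZrCl2 (cat.), ClCH2CH2Cl, 0→20 °C; then I2, THF, −30 °C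
Reagents that add atoms: trimethylaluminum, C[Al](C)C; iodine, II
Why: Negishi Zr-catalysed carboalumination. Syn addition of Me–Al to the terminal alkyne puts the methyl on the internal carbon. Al→I exchange with retention gives the E-trisubstituted vinyl iodide, which sets the C12=C14 geometry.

**Step 9**
Reactants: 11
Product: 12 ((E)-5-iodo-4-methylpent-4-enal)
Conditions: Dess–Martin periodinane, NaHCO3, CH2Cl2, 0 °C
Reagents that add atoms: none
Why: Mild oxidation that leaves the vinyl iodide intact.

**Step 10**
Reactants: 13 (methyl bromoacetate)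
Product: 14 (methyl 2-[bis(2,2,2-trifluoroethoxy)phosphoryl]acetate)
Conditions: HP(O)(OCH2CF3)2, NaH, THF, 0→20 °C
Reagents that add atoms: bis(2,2,2-trifluoroethyl) phosphite, O=[PH](OCC(F)(F)F)OCC(F)(F)F
Why: Michaelis–Becker alkylation of the phosphite anion. The electron-poor phosphonate is what makes the later HWE Z-selective.

**Step 11**
Reactants: 14; 15 (5-bromo-2-methylpent-2-ene)
Product: 16 (methyl 2-[bis(trifluoroethoxy)phosphoryl]-6-methylhept-5-enoate)
Conditions: NaH, THF/DMF, 0 °C; then 15, NaI (cat.), 20→50 °C
Reagents that add atoms: none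
Why: Mono-C-alkylation of the stabilised phosphonate carbanion gives the α-homoprenyl phosphonate. The racemic α-carbon is irrelevant because it is deprotonated in the next step.

**Step 12**
Reactants: 12; 16
Product: 17 (methyl (2Z,6E)-7-iodo-6-methyl-2-(4-methylpent-3-en-1-yl)hepta-2,6-dienoate)
Conditions: KHMDS, 18-crown-6, THF, −78 °C
Reagents that add atoms: none
Why: Still–Gennari-type HWE. The fast, irreversible elimination from the syn oxaphosphetane places the ester cis to the aldehyde-derived chain, giving the (Z)-acrylate required by the target. The E-vinyl iodide is retained.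

**Step 13**
Reactants: 9; 17
Product: 18 (methyl ester, aryl TBS ether of the target)
Conditions: (i) 9-BBN, THF, 20 °C, 4 h; (ii) 17, Pd(dppf)Cl2 (10 mol%), K3PO4 (3 M aq.), THF/DMF, 20 °C, 12 h
Reagents that add atoms: none (9-BBN is lost as boron by-product; only H is added)
Why: 9-BBN hydroborates the unhindered terminal vinyl group anti-Markovnikov and leaves the ring alkene, then B-alkyl Suzuki–Miyaura coupling joins C15 to C14. This is the fragment-joining step. Coupling proceeds with retention of the alkene geometry, and the quaternary centre is not involved.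

**Step 14**
Reactants: 18
Product: 19 ((S)-sargachromenol)
Conditions: LiOH·H2O, THF/MeOH/H2O (3:1:1), 45 °C, 24 h; then NaH2PO4/HCl to pH 3
Reagents that add atoms: water, O
Why: Saponification of the hindered methyl ester and base cleavage of the aryl silyl ether in one pot. The alkenes have no acidic α-H on the sp2 carbons, and the Z/E geometries and the C2 stereocentre are untouched.

## Compound list
1 | o-cresol | Cc1ccccc1O | starting material
2 | 2-methylbenzene-1,4-diol | Cc1cc(O)ccc1O | intermediate
3 | 4-(TBSO)-2-methylphenol | Cc1cc(O[Si](C)(C)C(C)(C)C)ccc1O | intermediate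
4 | 2-bromo-4-(TBSO)-6-methylphenol | Cc1cc(O[Si](C)(C)C(C)(C)C)cc(Br)c1O | intermediate
5 | 2-methyl-2-vinyloxirane (racemic) | C=CC1(C)CO1 | starting material
6 | (2R)-2-[2-bromo-4-(TBSO)-6-methylphenoxy]-2-methylbut-3-en-1-ol | OC[C@@](C)(C=C)Oc1c(Br)cc(O[Si](C)(C)C(C)(C)C)cc1C | intermediate
7 | ((2R)-6-(TBSO)-2,8-dimethyl-2H-chromen-2-yl)methanol | OC[C@@]1(C)C=Cc2cc(O[Si](C)(C)C(C)(C)C)cc(C)c2O1 | intermediate
8 | (2R)-6-(TBSO)-2,8-dimethyl-2H-chromene-2-carbaldehyde | O=C[C@@]1(C)C=Cc2cc(O[Si](C)(C)C(C)(C)C)cc(C)c2O1 | intermediate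
9 | (2S)-6-(TBSO)-2,8-dimethyl-2-vinyl-2H-chromene | C=C[C@@]1(C)C=Cc2cc(O[Si](C)(C)C(C)(C)C)cc(C)c2O1 | intermediate
10 | 4-pentyn-1-ol | C#CCCCO | starting material
11 | (E)-5-iodo-4-methylpent-4-en-1-ol | I/C=C(\C)CCCO | intermediate
12 | (E)-5-iodo-4-methylpent-4-enal | I/C=C(\C)CCC=O | intermediate
13 | methyl bromoacetate | BrCC(=O)OC | starting material
14 | methyl 2-[bis(2,2,2-trifluoroethoxy)phosphoryl]acetate | COC(=O)CP(=O)(OCC(F)(F)F)OCC(F)(F)F | intermediate
15 | 5-bromo-2-methylpent-2-ene | CC(C)=CCCBr | starting material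
16 | methyl 2-[bis(trifluoroethoxy)phosphoryl]-6-methylhept-5-enoate | COC(=O)C(CCC=C(C)C)P(=O)(OCC(F)(F)F)OCC(F)(F)F | intermediate
17 | methyl (2Z,6E)-7-iodo-6-methyl-2-(4-methylpent-3-en-1-yl)hepta-2,6-dienoate | CC(C)=CCC/C(=C/CC/C(C)=C/I)C(=O)OC | intermediate
18 | methyl ester / aryl TBS ether of the target | CC(C)=CCC/C(=C/CC/C(C)=C/CC[C@@]1(C)C=Cc2cc(O[Si](C)(C)C(C)(C)C)cc(C)c2O1)C(=O)OC | intermediate
19 | (S)-sargachromenol | CC(C)=CCC/C(=C/CC/C(C)=C/CC[C@@]1(C)C=Cc2cc(O)cc(C)c2O1)C(=O)O | target

**Total steps:** 14.
**Longest linear sequence:** 9 (o-cresol → 2 → 3 → 4 → 6 → 7 → 8 → 9 → 18 → 19), which is 9/14 ≈ 0.64 of the total.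

## Three steps most likely to fail
1. **Step 4 (Pd-AAA with a 2,6-disubstituted phenol).** Branched selectivity and ee may be poor for this hindered nucleophile. *Fallback:* make racemic 6 with an achiral Pd catalyst, carry it to alcohol 7, and resolve 7 by lipase-catalysed acetylation (vinyl acetate) or preparative chiral HPLC.
2. **Step 5 (6-endo Heck).** 5-exo cyclisation to a 3-methylenedihydrobenzofuran may compete. *Fallback:* vinylate the aryl bromide of 6 (vinyl-BF3K, Pd), then close the ring by Grubbs II ring-closing metathesis.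
3. **Step 12 (Z-selective HWE with an α-alkyl phosphonate).** The Z:E ratio may fall below about 9:1. *Fallback:* a different alkene construction. Convert TMS-protected pent-4-ynal to the 1,1-dibromoalkene, couple trans-selectively with 4-methylpent-3-enylzinc (Negishi), and methoxycarbonylate the remaining (Z)-vinyl bromide (Pd/CO/MeOH). Then remove the TMS group and apply carboalumination/iodination to reach 17.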